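Compound numbers are those of the compound list after the steps.

## Analysis of the target

The target 20 is a flavone: a γ-pyranone (ring C) fused through C4a and C8a to a benzene ring (ring A), with a 4-methoxyphenyl group (ring B) at C2. Ring A carries oxygen on every free carbon, as methoxy groups at C5, C6 and C8 and a single free hydroxyl at C7. There is no stereocentre, so the problem is entirely one of regiochemistry. The sensitive points are the pyranone, which strong nucleophiles can open at C2 and hydrogenation can saturate at C2=C3, and the C5 methoxy group peri to the C4 carbonyl, which Lewis acids cleave first. The main difficulty is that exactly the C7 oxygen of four contiguous ring A oxygens must stay unmethylated. In a polyhydroxyflavone the C7 hydroxyl is the most acidic and most easily alkylated and the chelated C5 hydroxyl the least, so late methylation runs opposite to what is needed. The strategy rests on O1 and the carbonyl carbon C4 sitting on the neighbouring ring A carbons C8a and C4a, with a methoxy group on C5 next to C4a. An aryne whose triple bond spans C4a and C8a is polarised by that methoxy group, so that an oxygen nucleophile goes to C8a and the carbanion, and with it the acyl carbon, to C4a. A 3-arylpropiolic acid then supplies O1, C4, C3, C2 and ring B in one component.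

## Retrosynthetic reasoning

**C8–O bond.** In 20 the C8 methoxy group is the only ring A substituent that can be replaced by hydrogen in a precursor while remaining easy to reinstall. Cutting it leads to bromide 19 and then to phenol 18. In 18, C8 is the single unsubstituted ring A carbon and is activated by the ortho hydroxyl, the para C5 methoxy group and the ring oxygen. The forward steps must brominate only there and then exchange bromide for methoxide under copper mediation. The gain is that the ring-forming step need not deal with a fully substituted ring A, because a hydrogen at C8 leaves C8a open.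

**O7–H bond.** The hydroxyl of 18 is traced to benzyl ether 17. The benzyl group marks, from the start, the one oxygen that must end free. It tolerates base, organolithium reagents and fluoride, and it leaves by hydrogenolysis without touching the methyl ethers.

**O1–C8a, C4–C4a and O1–C2 (key disconnection).** Cutting these three bonds of 17 together gives aryne 15, stored as silyl triflate 13, and acid 14. Cuts inside ring C at C2–C3 or C3–C4 would instead lead to a pentasubstituted ortho-acylphenol of ring A, whose acyl group would have to be placed between two oxygen-bearing carbons with no regiochemical handle. The chosen cut lets the C5 methoxy group decide the regiochemistry. Forward, the carboxylate of 14 must add through oxygen at C8a, the resulting carbanion at C4a must take the acyl carbon, and the phenoxide of ynone 16 must close ring C by 6-endo addition.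

**C–Si and O–S bonds of 13.** The triflate is cut back to carbamate 11 and the silyl group to a carbamate-directed metalation of 7, itself made from phenol 6. In 7 the carbamate has only one ortho hydrogen, so the silyl group can only enter at the carbon that becomes C8a.

**Aryl C–O bond of 6.** The phenol oxygen of 6 is traced through formate 5 to the formyl group of aldehyde 4 (aryl migration in a Baeyer–Villiger oxidation). An aldehyde at this carbon is what makes the earlier ether pattern easy to set.

**Ether bonds of 4.** Removing the two methyl groups gives 3, and removing the benzyl group gives 1 and 2. In 1 the hydroxyl para to the formyl group is the most acidic, so a single equivalent of 2 under weak base goes there, and the two remaining hydroxyls are then methylated together.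

## Alternatives that were turned down

**Alternative 1: late oxygenation of a purchased flavone at C6 and C8.** The disconnection is at the C6–O and C8–O bonds; the skeleton is bought as acacetin A1. Forward, A1 is brominated to 6,8-dibromoacacetin A2, and both bromides are displaced with NaOMe/CuBr in DMF to give the 5,7-dihydroxy-6,8-dimethoxy flavone A3.

- For it: no ring construction is needed, the substitution chemistry is the same kind used at the end of the chosen route, and about five steps should reach 20.
- Against it: A3 has both the C5 and C7 hydroxyls free, while 20 needs C5 methylated and C7 free. Direct methylation goes to O7 first, so O7 must be protected, the chelated O5 methylated under forcing conditions, and O7 released again.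
- Against it: two copper substitutions at positions each flanked by two oxygens must both go to completion on a dianionic, very electron-rich ring. Partial reduction would give 6- and 8-monomethoxy products that are hard to separate.
- Comparison: on step count this alternative is clearly stronger (about five steps against ten). The chosen strategy offers instead an oxygen pattern that is differentiated from the first step, with O7 marked by benzyl and O5 never a chelated phenol. It also needs only one copper substitution, and ring B can be varied through the propiolic acid, independent of the supply of a natural flavone.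

**Alternative 2: Claisen folding of a linear aroyl polyketo ester.** The disconnection is at C4a–C8a of ring A and O1–C2 of ring C, so that both rings come from the open-chain tetraketo ester A5. Forward, Mg(OMe)2 templates attack of C6 of A5 on the ester carbon to form ring A, and acid then dehydrates the new phenol onto the aryl ketone to give acacetin A4, the same compound as A1.

- For it: two rings form from one acyclic precursor with no aromatic starting material for ring A and no protecting group before ring formation. On ring-forming economy it is stronger than the chosen route, which closes one ring.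
- Against it: A4 is a purchasable compound. A5 must be assembled by polyanion acylations, is labile, and can fold by aldol or pyranone-forming modes other than the desired Claisen closure.
- Against it: after the key step all the work of alternative 1 (C6 and C8 oxygenation, O5/O7 differentiation) still remains.
- Comparison: it is alternative 1 with a difficult preface. The chosen strategy forms three bonds in one operation from two stable components and has three of the four ring A oxygens correctly differentiated before the ring is made.

**Alternative 3: ring A annulated onto a pyranone from a squaric ester.** The disconnection is at C8–C8a (and earlier C4a–C5), building ring A onto a preformed 2-aryl-pyran-4-one. Forward, heating the 4-hydroxy-4-pyranonylcyclobutenone A7 (from a 3-metallated 2-arylpyranone and a dibenzyl squarate) opens the four-membered ring to a vinylketene. Its ketene carbon closes onto the pyranone carbon next to the ring oxygen, and tautomerisation gives the 5,8-hydroquinone A6.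

- For it: all four ring A oxygens arrive with the ring, so no late aromatic substitution at C8 is needed. On this point it is stronger than the chosen route, which spends two steps on C8.
- Against it: the symmetric squarate delivers O6 and O7 with the same protecting group and O5 and O8 as the same free phenol, whereas 20 needs O5, O6 and O8 methylated and O7 alone free. After methylating the hydroquinone the two benzyl ethers cannot be told apart, and after removing both, the more acidic O7 would be methylated before O6.
- Against it: a mixed benzyl methyl squarate would repair this only if the nucleophile chose one of two similar carbonyls. The metallated pyranone is itself a fragile nucleophile on an electrophilic ring, and A6 is an air-sensitive hydroquinone.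
- Comparison: the chosen strategy settles the O7 differentiation at the outset from the acidity order of 1 and uses a bench-stable silyl triflate and a commercial acid as partners, at the price of the two-step C8 oxygenation.

Key step: step 7

Assumption: the N–Si bond formed in step 5 is hydrolysed on the acidic aqueous work-up of that step, so the N–H carbamate 11 is what is isolated.

## Route

Step 1
Reactants: 1 2,3,4-trihydroxybenzaldehyde; 2 benzyl bromide
Product: 3 4-(benzyloxy)-2,3-dihydroxybenzaldehyde
Conditions: BnBr (1.05 equiv), NaHCO3, NaI (cat.), DMF, 40 °C
Reagents that add atoms: none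
Why: Williamson ether synthesis under a base too weak to ionise more than the most acidic phenol; the 4-hydroxyl is para to the formyl group, while the 2-hydroxyl is held in a hydrogen bond to the carbonyl and the 3-hydroxyl is not conjugated, so one equivalent of 2 should go to O4.

Step 2
Reactants: 3 4-(benzyloxy)-2,3-dihydroxybenzaldehyde
Product: 4 4-(benzyloxy)-2,3-dimethoxybenzaldehyde
Conditions: MeI (3 equiv), K2CO3, DMF, 40 °C
Reagents that add atoms: iodomethane, CI
Why: Exhaustive Williamson methylation; the stronger base and excess iodomethane also alkylate the chelated 2-hydroxyl, and nothing else in 3 reacts.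

Step 3
Reactants: 4 4-(benzyloxy)-2,3-dimethoxybenzaldehyde
Product: 6 4-(benzyloxy)-2,3-dimethoxyphenol, via aryl formate 5 (not isolated)
Conditions: mCPBA, CH2Cl2, 0 °C to rt; then K2CO3, MeOH, rt
Reagents that add atoms: 3-chloroperoxybenzoic acid, O=C(OO)c1cccc(Cl)c1
Why: Baeyer–Villiger oxidation of an electron-rich benzaldehyde; the aryl group, carrying ortho and para alkoxy donors, migrates in preference to hydrogen to give formate 5, which mild methanolysis cleaves to the phenol without affecting the ethers.

Step 4
Reactants: 6 4-(benzyloxy)-2,3-dimethoxyphenol
Product: 7 4-(benzyloxy)-2,3-dimethoxyphenyl propan-2-ylcarbamate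
Conditions: iPrNCO, Et3N (cat.), CH2Cl2, rt
Reagents that add atoms: isopropyl isocyanate, CC(C)N=C=O
Why: Amine-catalysed addition of a phenol to an isocyanate; it installs a strong ortho-directing group that can later be removed under mild base.

Step 5
Reactants: 7 4-(benzyloxy)-2,3-dimethoxyphenyl propan-2-ylcarbamate
Product: 11 4-(benzyloxy)-2,3-dimethoxy-6-(trimethylsilyl)phenyl propan-2-ylcarbamate, via N-silyl carbamate 8 (not isolated), via aryllithium 9 (not isolated), via bis-silyl carbamate 10 (not isolated)
Conditions: TBSOTf, TMEDA, Et2O, 0 °C to rt; n-BuLi, TMEDA, −78 °C; TMSCl, −78 °C to rt; aq. NaHSO4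
Reagents that add atoms: chlorotrimethylsilane, C[Si](C)(C)Cl
Why: Directed ortho-metalation of an O-aryl carbamate whose N–H is masked in the flask as the N-silyl derivative 8; the carbamate has a single ortho hydrogen and is a far stronger director than the benzyl or methyl ethers, so lithiation should occur only at the future C8a. The low temperature holds back the anionic Fries shift and benzylic deprotonation until chlorotrimethylsilane has trapped 9.

Step 6
Reactants: 11 4-(benzyloxy)-2,3-dimethoxy-6-(trimethylsilyl)phenyl propan-2-ylcarbamate
Product: 13 4-(benzyloxy)-2,3-dimethoxy-6-(trimethylsilyl)phenyl trifluoromethanesulfonate, via silylphenol 12 (not isolated)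
Conditions: DBU, Et2NH, MeCN, 40 °C; then PhNTf2, rt
Reagents that add atoms: N-phenylbis(trifluoromethanesulfonimide), O=S(=O)(N(c1ccccc1)S(=O)(=O)C(F)(F)F)C(F)(F)F
Why: E1cB cleavage of the secondary carbamate (N-deprotonation, loss of the phenoxide, trapping of the isocyanate by diethylamine as a urea), followed by O-sulfonylation of the phenoxide in the same flask; the conditions are free of fluoride and acid, so the aryl–silicon bond should survive.

Step 7
Reactants: 13 4-(benzyloxy)-2,3-dimethoxy-6-(trimethylsilyl)phenyl trifluoromethanesulfonate; 14 3-(4-methoxyphenyl)propiolic acid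
Product: 17 7-(benzyloxy)-5,6-dimethoxy-2-(4-methoxyphenyl)-4H-chromen-4-one, via aryne 15 (not isolated), via hydroxyaryl ynone 16 (not isolated)
Conditions: CsF (5 equiv), THF, 125 °C, sealed tube
Reagents that add atoms: none
Why: Fluoride attacks silicon of 13 and triflate leaves, giving aryne 15 whose triple bond spans the future C4a and C8a. The C5 methoxy group, by its inductive pull, makes the remote aryne carbon (C8a, flanked only by C8–H) the electrophilic one, so the caesium carboxylate of 14 bonds through oxygen at C8a and the carbanion develops at C4a next to the methoxy group. That carbanion attacks the ester carbonyl two atoms away through a four-membered transition state and the strained adduct opens to the phenoxide of ynone 16, an anionic Fries-type O-to-C acyl shift that makes C4a–C4. The phenoxide then adds to the alkyne carbon β to the ketone in a 6-endo-dig oxa-Michael closure (O1–C2) and the allenolate is protonated at C3, which completes ring C. The closest known reaction type is the insertion of arynes into the C–O bond of carboxylic acids to give ortho-hydroxyaryl ketones, run with a 3-arylpropiolic acid so that the flavone forms in the same flask. No stereocentre is created. The step needs three selectivities: oxygen at C8a and not C4a, secured by the C5 methoxy group and the open C8 side; acyl transfer faster than protonation of the carbanion or its conjugate addition to the alkyne, secured by an aprotic solvent, excess CsF that holds HF as CsHF2 and the Z conformation of the aryl ester that keeps the alkyne away from the anion; and 6-endo over 5-exo closure, secured by the polarisation of the ynone toward its β-carbon.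

Step 8
Reactants: 17 7-(benzyloxy)-5,6-dimethoxy-2-(4-methoxyphenyl)-4H-chromen-4-one
Product: 18 7-hydroxy-5,6-dimethoxy-2-(4-methoxyphenyl)-4H-chromen-4-one
Conditions: H2 (1 atm), Pd/C, EtOAc/MeOH, rt
Reagents that add atoms: none
Why: Hydrogenolysis of an aryl benzyl ether; the C2=C3 bond is part of an aryl-conjugated vinylogous ester and is reduced much more slowly, so stopping at one equivalent of hydrogen should leave the pyranone intact.

Step 9
Reactants: 18 7-hydroxy-5,6-dimethoxy-2-(4-methoxyphenyl)-4H-chromen-4-one
Product: 19 8-bromo-7-hydroxy-5,6-dimethoxy-2-(4-methoxyphenyl)-4H-chromen-4-one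
Conditions: NBS (1.05 equiv), DMF, 0 °C
Reagents that add atoms: N-bromosuccinimide, O=C1CCC(=O)N1Br
Why: Electrophilic aromatic bromination; C8 is the only free ring A carbon and is ortho to the hydroxyl, ortho to the ring oxygen and para to the C5 methoxy group, so it should be much more nucleophilic than C3 or the carbonyl-deactivated ring B.

Step 10
Reactants: 19 8-bromo-7-hydroxy-5,6-dimethoxy-2-(4-methoxyphenyl)-4H-chromen-4-one
Product: 20 7-hydroxy-5,6,8-trimethoxy-2-(4-methoxyphenyl)-4H-chromen-4-one
Conditions: NaOMe (excess), CuBr, DMF/MeOH, 100 °C; then dil. HCl
Reagents that add atoms: sodium methoxide, C[O-].[Na+]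
Why: Ullmann-type copper-mediated methoxylation of an aryl bromide ortho to a phenoxide, the same situation as the conversion of an ortho-bromophenol aldehyde into its methoxy analogue; the C7 phenoxide formed under the conditions also makes the pyranone electron-rich and so protects C2 from methoxide.

## Compound list

1 | 2,3,4-trihydroxybenzaldehyde | O=Cc1ccc(O)c(O)c1O | starting material
2 | benzyl bromide | BrCc1ccccc1 | starting material
3 | 4-(benzyloxy)-2,3-dihydroxybenzaldehyde | O=Cc1ccc(OCc2ccccc2)c(O)c1O | intermediate
4 | 4-(benzyloxy)-2,3-dimethoxybenzaldehyde | COc1c(C=O)ccc(OCc2ccccc2)c1OC | intermediate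
5 | 4-(benzyloxy)-2,3-dimethoxyphenyl formate | COc1c(OC=O)ccc(OCc2ccccc2)c1OC | intermediate
6 | 4-(benzyloxy)-2,3-dimethoxyphenol | COc1c(O)ccc(OCc2ccccc2)c1OC | intermediate
7 | 4-(benzyloxy)-2,3-dimethoxyphenyl propan-2-ylcarbamate | COc1c(OC(=O)NC(C)C)ccc(OCc2ccccc2)c1OC | intermediate
8 | 4-(benzyloxy)-2,3-dimethoxyphenyl N-(tert-butyldimethylsilyl)-N-(propan-2-yl)carbamate | COc1c(OC(=O)N(C(C)C)[Si](C)(C)C(C)(C)C)ccc(OCc2ccccc2)c1OC | intermediate
9 | [5-(benzyloxy)-2-{[(tert-butyldimethylsilyl)(propan-2-yl)carbamoyl]oxy}-3,4-dimethoxyphenyl]lithium | COc1c(OC(=O)N(C(C)C)[Si](C)(C)C(C)(C)C)c([Li])cc(OCc2ccccc2)c1OC | intermediate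
10 | 4-(benzyloxy)-2,3-dimethoxy-6-(trimethylsilyl)phenyl N-(tert-butyldimethylsilyl)-N-(propan-2-yl)carbamate | COc1c(OC(=O)N(C(C)C)[Si](C)(C)C(C)(C)C)c([Si](C)(C)C)cc(OCc2ccccc2)c1OC | intermediate
11 | 4-(benzyloxy)-2,3-dimethoxy-6-(trimethylsilyl)phenyl propan-2-ylcarbamate | COc1c(OC(=O)NC(C)C)c([Si](C)(C)C)cc(OCc2ccccc2)c1OC | intermediate
12 | 4-(benzyloxy)-2,3-dimethoxy-6-(trimethylsilyl)phenol | COc1c(O)c([Si](C)(C)C)cc(OCc2ccccc2)c1OC | intermediate
13 | 4-(benzyloxy)-2,3-dimethoxy-6-(trimethylsilyl)phenyl trifluoromethanesulfonate | COc1c(OCc2ccccc2)cc([Si](C)(C)C)c(OS(=O)(=O)C(F)(F)F)c1OC | intermediate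
14 | 3-(4-methoxyphenyl)propiolic acid | COc1ccc(C#CC(=O)O)cc1 | starting material
15 | 5-(benzyloxy)-3,4-dimethoxybenzyne (1,2-didehydrobenzene) | COC1=C(OC)C(OCc2ccccc2)=CC#C1 | intermediate
16 | 1-[4-(benzyloxy)-2-hydroxy-5,6-dimethoxyphenyl]-3-(4-methoxyphenyl)prop-2-yn-1-one (present as its caesium phenoxide) | COc1ccc(C#CC(=O)c2c(O)cc(OCc3ccccc3)c(OC)c2OC)cc1 | intermediate
17 | 7-(benzyloxy)-5,6-dimethoxy-2-(4-methoxyphenyl)-4H-chromen-4-one | COc1ccc(-c2cc(=O)c3c(OC)c(OC)c(OCc4ccccc4)cc3o2)cc1 | intermediate
18 | 7-hydroxy-5,6-dimethoxy-2-(4-methoxyphenyl)-4H-chromen-4-one | COc1ccc(-c2cc(=O)c3c(OC)c(OC)c(O)cc3o2)cc1 | intermediate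
19 | 8-bromo-7-hydroxy-5,6-dimethoxy-2-(4-methoxyphenyl)-4H-chromen-4-one | COc1ccc(-c2cc(=O)c3c(OC)c(OC)c(O)c(Br)c3o2)cc1 | intermediate
20 | 7-hydroxy-5,6,8-trimethoxy-2-(4-methoxyphenyl)-4H-chromen-4-one (7-hydroxy-4',5,6,8-tetramethoxyflavone) | COc1ccc(-c2cc(=O)c3c(OC)c(OC)c(O)c(OC)c3o2)cc1 | target

## Step count and least certain steps

Total: 10 steps. Longest linear sequence: 10 steps, from 1 to 20; acid 14 enters at step 7.

**Step 7 (key step).** The most likely failure is proton transfer to the C4a carbanion before the acyl shift, which stops the sequence at the aryl ester. Conjugate addition of that carbanion to the alkyne, or decarboxylation of the propiolate at 125 °C, are further possibilities.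

The fallback sets out from silyl triflate 13 and returns at flavone 17:
- Aryne 15 is generated with CsF in N,N-dimethylformamide at room temperature, where it inserts into the C=O bond of the solvent. Aqueous work-up hydrolyses the aminal to 4-(benzyloxy)-2-hydroxy-5,6-dimethoxybenzaldehyde F1. The oxygen again goes to the carbon remote from the methoxy group, but there is no acid proton and no heating of an alkynoic acid.
- The lithium acetylide of 1-ethynyl-4-methoxybenzene (more than two equivalents, THF, −78 °C) adds to F1 to give racemic 1-[4-(benzyloxy)-2-hydroxy-5,6-dimethoxyphenyl]-3-(4-methoxyphenyl)prop-2-yn-1-ol F2.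
- MnO2 in CH2Cl2 oxidises the benzylic, propargylic alcohol to ynone 16, and K2CO3 in acetone closes 16 to 17.

**Step 5.** The risks are deprotonation at the benzylic CH2 of the benzyl ether (with Wittig rearrangement on warming), metalation ortho to the benzyloxy group, or carbamoyl migration before the silyl chloride has reacted.

The fallback sets out from phenol 6 and returns at silyl triflate 13:
- Bromination ortho to the hydroxyl (NBS, iPr2NH (cat.), CH2Cl2, 0 °C) gives 4-(benzyloxy)-6-bromo-2,3-dimethoxyphenol F3.
- Hexamethyldisilazane converts F3 into [4-(benzyloxy)-6-bromo-2,3-dimethoxyphenoxy]trimethylsilane F4.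
- n-BuLi in THF at −78 °C exchanges bromine for lithium much faster than it deprotonates a benzylic position. The silyl group then moves from oxygen to carbon (retro-Brook rearrangement) to give the lithium salt of silylphenol 12, and Tf2O added to the same flask gives 13.
- Deprotonation is thereby replaced by halogen–metal exchange, and the regiochemistry is set in the bromination.

**Step 10.** The risks are reductive loss of bromine during the copper cycle and opening of the pyranone by methoxide at C2 under prolonged heating.

The fallback sets out from bromide 19 and returns at target 20: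
- Re-benzylation with 2 (K2CO3, DMF) gives 7-(benzyloxy)-8-bromo-5,6-dimethoxy-2-(4-methoxyphenyl)-4H-chromen-4-one F5.
- Palladium-catalysed C–O coupling with methanol (Pd2(dba)3, tBuBrettPhos, Cs2CO3, toluene, 80 °C) gives 7-(benzyloxy)-5,6,8-trimethoxy-2-(4-methoxyphenyl)-4H-chromen-4-one F6. The bulky biarylphosphine makes C–O reductive elimination from divalent palladium faster than β-hydride elimination.
- Hydrogenolysis (H2, Pd/C, as in step 8) gives 20.

**Step 1.** The risk is loss of site selectivity, with alkylation at O3 or a second alkylation.

The fallback sets out from benzyl bromide 2 and returns at phenol 6, bypassing steps 1 to 3: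
- 2,3-Dimethoxycyclohexa-2,5-diene-1,4-dione F7, made by oxidising commercial 2,3-dimethoxyphenol with (KSO3)2NO, is reduced with Na2S2O4 to 2,3-dimethoxybenzene-1,4-diol F8.
- F8 is symmetric, so alkylation with one equivalent of 2 (K2CO3, acetone) can give only one monoether, which is 6. The dibenzyl ether and unreacted F8 are removed by base extraction and chromatography.
- A regiochemical question is thereby exchanged for a statistical mono-alkylation.

## Further compounds

F1 | step 7 | 4-(benzyloxy)-2-hydroxy-5,6-dimethoxybenzaldehyde | COc1c(OCc2ccccc2)cc(O)c(C=O)c1OC
F2 | step 7 | 1-[4-(benzyloxy)-2-hydroxy-5,6-dimethoxyphenyl]-3-(4-methoxyphenyl)prop-2-yn-1-ol (racemic) | COc1ccc(C#CC(O)c2c(O)cc(OCc3ccccc3)c(OC)c2OC)cc1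
F3 | step 5 | 4-(benzyloxy)-6-bromo-2,3-dimethoxyphenol | COc1c(O)c(Br)cc(OCc2ccccc2)c1OC
F4 | step 5 | [4-(benzyloxy)-6-bromo-2,3-dimethoxyphenoxy]trimethylsilane | COc1c(O[Si](C)(C)C)c(Br)cc(OCc2ccccc2)c1OC
F5 | step 10 | 7-(benzyloxy)-8-bromo-5,6-dimethoxy-2-(4-methoxyphenyl)-4H-chromen-4-one | COc1ccc(-c2cc(=O)c3c(OC)c(OC)c(OCc4ccccc4)c(Br)c3o2)cc1
F6 | step 10 | 7-(benzyloxy)-5,6,8-trimethoxy-2-(4-methoxyphenyl)-4H-chromen-4-one | COc1ccc(-c2cc(=O)c3c(OC)c(OC)c(OCc4ccccc4)c(OC)c3o2)cc1
F7 | step 1 | 2,3-dimethoxycyclohexa-2,5-diene-1,4-dione | COC1=C(OC)C(=O)C=CC1=O
F8 | step 1 | 2,3-dimethoxybenzene-1,4-diol | COc1c(O)ccc(O)c1OC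
A1 | alternative 1 | 5,7-dihydroxy-2-(4-methoxyphenyl)-4H-chromen-4-one (acacetin) | COc1ccc(-c2cc(=O)c3c(O)cc(O)cc3o2)cc1
A2 | alternative 1 | 6,8-dibromo-5,7-dihydroxy-2-(4-methoxyphenyl)-4H-chromen-4-one (6,8-dibromoacacetin) | COc1ccc(-c2cc(=O)c3c(O)c(Br)c(O)c(Br)c3o2)cc1
A3 | alternative 1 | 5,7-dihydroxy-6,8-dimethoxy-2-(4-methoxyphenyl)-4H-chromen-4-one | COc1ccc(-c2cc(=O)c3c(O)c(OC)c(O)c(OC)c3o2)cc1
A4 | alternative 2 | 5,7-dihydroxy-2-(4-methoxyphenyl)-4H-chromen-4-one (acacetin, the same compound as A1) | COc1ccc(-c2cc(=O)c3c(O)cc(O)cc3o2)cc1
A5 | alternative 2 | methyl 9-(4-methoxyphenyl)-3,5,7,9-tetraoxononanoate | COC(=O)CC(=O)CC(=O)CC(=O)CC(=O)c1ccc(OC)cc1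
A6 | alternative 3 | 6,7-bis(benzyloxy)-5,8-dihydroxy-2-(4-methoxyphenyl)-4H-chromen-4-one | COc1ccc(-c2cc(=O)c3c(O)c(OCc4ccccc4)c(OCc4ccccc4)c(O)c3o2)cc1
A7 | alternative 3 | 2,3-bis(benzyloxy)-4-hydroxy-4-[6-(4-methoxyphenyl)-4-oxo-4H-pyran-3-yl]cyclobut-2-en-1-one (racemic) | O=C1C(OCc2ccccc2)=C(OCc2ccccc2)C1(O)c1coc(-c2ccc(OC)cc2)cc1=O
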